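**Retrosynthetic overview** (cembrane locants: C1–C14 ring; lactone C15 = α-carbon, C16 = C=O, C17 = exocyclic CH2, ring O on C14)
1. Target 35 ⇐ cis-fused lactone 32 (C13 epimer) by O7 acetylation and Mitsunobu acetylation with inversion at C13; 32 ⇐ hydroxy acid 31 by lactonisation (O14–C16; last ring).
2. Key disconnection: 31 ⇐ open-chain allenyl aldehyde 28 + CO2. One Ni(0) carboxylative allyl transfer makes C15–C16 and C1–C14 together and closes the 14-membered carbocycle. Enabling feature: in the α-methylene-γ-butyrolactone ring (O–C16–C15–C1–C14), C1–C15(=C17H2) is a terminal allene in disguise, C16 is CO2 and C14–O is an aldehyde.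
3. 28 ⇐ vinyl bromide 17 (C8–C14) + epoxy aldehyde 8 (C1–C7 with C15 and C17 as a propargyl unit), joined at C7–C8; C7 set by oxidation/CBS reduction.
4. 8 ⇐ geraniol (asymmetric epoxidation sets the C3/C4 epoxide); 17 ⇐ an E-allylic alcohol (asymmetric epoxidation, then Me3Al opening sets C12/C13).
5. Ring order: epoxide (step 2) → 14-membered ring (step 19) → γ-lactone (step 20).

Key step: step 19

Remark (numbering): C3–C4 is the epoxide (methyl C18 on C4); C7 and C13 carry the acetates; C8 carries the exocyclic methylene C19; C12 carries methyl C20.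
Remark (chemistry): C13 is built and carried as its S epimer (anti to the C12 methyl). A non-chelating α-silyloxy aldehyde should be attacked anti to the C13 oxygen, and this is the sense needed only if C13 is epimeric; step 23 then inverts C13 while installing its acetate.
Assumption: but-3-en-1-ylmagnesium bromide is bought as its THF solution.

**Fragment C1–C7**

Step 1
Reactants: 1 prop-2-yn-1-ol
Product: 2 1-methoxy-4-[(prop-2-yn-1-yloxy)methyl]benzene (PMB propargyl ether)
Conditions: NaH, PMBCl, cat. Bu4NI, THF, 0 °C → rt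
Reagents that add atoms: 4-methoxybenzyl chloride, COc1ccc(CCl)cc1
Why: Williamson ether synthesis of a primary alkoxide with a benzylic chloride; no stereocenter is involved.

Step 2
Reactants: 3 geraniol
Product: 4 (2R,3R)-2,3-epoxygeraniol
Conditions: Ti(OiPr)4 (cat.), D-(−)-diethyl tartrate (cat.), t-BuOOH, 4 Å MS, CH2Cl2, −20 °C
Reagents that add atoms: tert-butyl hydroperoxide, CC(C)(C)OO
Why: Sharpless asymmetric epoxidation: the allylic hydroxyl directs the titanium–tartrate peroxide to the 2,3-olefin only, and D-(−)-tartrate delivers oxygen to the face that gives the (2R,3R)-epoxide, which becomes C3(R)/C4(R).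

Step 3
Reactants: 4 (2R,3R)-2,3-epoxygeraniol; 2 PMB propargyl ether
Product: 7 1-methoxy-4-[({4-[(2R,3R)-3-methyl-3-(4-methylpent-3-en-1-yl)oxiran-2-yl]but-2-yn-1-yl}oxy)methyl]benzene, via epoxy triflate 5 (not isolated), via lithium acetylide 6 (not isolated)
Conditions: 4: Tf2O, 2,6-lutidine, CH2Cl2, −78 °C; 2: n-BuLi, THF/DMPU, −78 °C; triflate solution added to the acetylide, −78 → −20 °C
Reagents that add atoms: none
Why: SN2 alkynylation of a primary epoxy triflate by a lithium acetylide, which at low temperature is far faster than epoxide opening, so the C2–C1 bond forms and both epoxide stereocenters stay untouched.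

Step 4
Reactants: 7 epoxy enyne PMB ether
Product: 8 3-[(2R,3R)-3-{4-[(4-methoxybenzyl)oxy]but-2-yn-1-yl}-2-methyloxiran-2-yl]propanal
Conditions: OsO4 (cat.), NaIO4, 2,6-lutidine, dioxane/H2O, rt
Reagents that add atoms: sodium periodate (terminal oxidant, oxygen delivered through OsO4), [Na+].[O-]I(=O)(=O)=O
Why: Lemieux–Johnson oxidation: OsO4 dihydroxylates the electron-rich trisubstituted alkene and not the alkyne, periodate cleaves the diol to the C7 aldehyde, and the lutidine buffer keeps the epoxide intact.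

**Fragment C8–C14**

Step 5
Reactants: 9 but-3-en-1-ylmagnesium bromide; 10 2,3-dibromoprop-1-ene
Product: 11 2-bromohepta-1,6-diene
Conditions: CuI (cat.), THF, 0 °C → rt
Reagents that add atoms: none
Why: Copper-catalysed allylic substitution of the Grignard reagent at the allylic C–Br bond (SN2 and SN2′ give the same product); the vinyl bromide is inert.

Step 6
Reactants: 11 2-bromohepta-1,6-diene; 12 methyl acrylate
Product: 13 methyl (2E)-7-bromoocta-2,7-dienoate
Conditions: Grubbs second-generation catalyst (cat.), CH2Cl2, 40 °C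
Reagents that add atoms: none
Why: Olefin cross-metathesis of a terminal alkene with an acrylate gives the E-enoate under thermodynamic control; the 1,1-disubstituted vinyl bromide does not enter the metathesis.

Step 7
Reactants: 13 methyl (2E)-7-bromoocta-2,7-dienoate
Product: 14 (2E)-7-bromoocta-2,7-dien-1-ol
Conditions: DIBAL-H, CH2Cl2, −78 °C
Reagents that add atoms: none
Why: 1,2-Reduction of an α,β-unsaturated ester to the allylic alcohol by DIBAL-H with the alkene geometry kept.

Step 8
Reactants: 14 (2E)-7-bromoocta-2,7-dien-1-ol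
Product: 15 [(2R,3R)-3-(4-bromopent-4-en-1-yl)oxiran-2-yl]methanol
Conditions: Ti(OiPr)4 (cat.), D-(−)-diethyl tartrate (cat.), t-BuOOH, 4 Å MS, CH2Cl2, −20 °C
Reagents that add atoms: tert-butyl hydroperoxide, CC(C)(C)OO
Why: Sharpless asymmetric epoxidation of an E-disubstituted allylic alcohol; D-(−)-tartrate gives the (2R,3R)-epoxy alcohol, fixing the C13 oxygen and the face from which C12 will be attacked.

Step 9
Reactants: 15 (2R,3R)-epoxy alcohol
Product: 16 (2S,3S)-7-bromo-3-methyloct-7-ene-1,2-diol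
Conditions: Me3Al, hexane/CH2Cl2, 0 °C → rt
Reagents that add atoms: trimethylaluminium, C[Al](C)C
Why: Hydroxyl-directed opening of a 2,3-epoxy alcohol by Me3Al at the distal carbon with inversion gives the 1,2-diol; this sets C12 (S, final) with methyl C20 and leaves C13 (S) anti to it.

Step 10
Reactants: 16 (2S,3S)-diol
Product: 17 (2S,3S)-7-bromo-3-methyloct-7-ene-1,2-diyl bis(tert-butyldimethylsilyl) ether
Conditions: TBSOTf, 2,6-lutidine, CH2Cl2, 0 °C
Reagents that add atoms: tert-butyldimethylsilyl triflate, CC(C)(C)[Si](C)(C)OS(=O)(=O)C(F)(F)F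
Why: Exhaustive silylation; the O13 silyl ether is the non-chelating group that later steers the aldehyde face, and the primary one can be removed selectively.

**Union and macrocycle**

Step 11
Reactants: 17 vinyl bromide; 8 epoxy aldehyde
Product: 19 coupled allylic alcohol (both C7 epimers): 17-O-PMB 13,14-bis-O-TBS C1–C14 chain with C15≡C1 alkyne; (3R,4R)-epoxide; C8=C19 methylene, via vinyllithium 18 (not isolated)
Conditions: 17, t-BuLi (2 equiv), Et2O, −78 °C; then 8, −78 °C; aq. NH4Cl
Reagents that add atoms: none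
Why: Bromine–lithium exchange and 1,2-addition of the 1,1-disubstituted vinyllithium to the aldehyde forms C7–C8; C7 is not controlled here because both epimers converge in step 12.

Step 12
Reactants: 19 coupled allylic alcohol
Product: 20 C7 enone (α-methylene ketone)
Conditions: Dess–Martin periodinane, NaHCO3, CH2Cl2, 0 °C → rt
Reagents that add atoms: none
Why: Dess–Martin oxidation of a secondary allylic alcohol under buffered, non-acidic conditions that leave the epoxide, PMB and silyl ethers alone.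

Step 13
Reactants: 20 C7 enone
Product: 21 (7R)-allylic alcohol
Conditions: (S)-2-methyl-CBS-oxazaborolidine (cat.), catecholborane, toluene, −78 °C
Reagents that add atoms: none
Why: Corey–Bakshi–Shibata reduction: the branched 1-alkylvinyl group (C8) acts as the large substituent on the (S)-oxazaborolidine–borane complex, so hydride reaches the face that gives the 7R carbinol, independent of the remote stereocenters.

Step 14
Reactants: 21 (7R)-allylic alcohol
Product: 22 7-O-TBS ether (17-O-PMB; 7,13,14-tris-O-TBS)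
Conditions: TBSCl, imidazole, cat. DMAP, DMF, rt
Reagents that add atoms: tert-butyldimethylsilyl chloride, CC(C)(C)[Si](C)(C)Cl
Why: Silylation under basic, non-Lewis-acidic conditions avoids epoxide opening by the C7 hydroxyl; a silyl ether is used because an allylic ester would be ionised by Ni(0) in step 19.

Step 15
Reactants: 22 PMB ether
Product: 23 propargylic alcohol (C17–OH)
Conditions: DDQ, CH2Cl2/pH 7 buffer, 0 °C → rt
Reagents that add atoms: none
Why: Oxidative cleavage of the PMB ether by DDQ, orthogonal to the three silyl ethers and harmless to the epoxide under buffering.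

Step 16
Reactants: 23 propargylic alcohol
Product: 26 terminal allene (C17H2=C15=C1H) with 7,13,14-tris-O-TBS, via sulfonylhydrazine adduct 24 (not isolated), via propargylic diazene 25 (not isolated)
Conditions: 2-nitrobenzenesulfonylhydrazide, PPh3, DEAD, THF, −15 °C → rt
Reagents that add atoms: none
Why: Myers allene synthesis: Mitsunobu N-alkylation of the hydrazide, loss of sulfinic acid to the propargylic diazene and retro-ene loss of N2 move hydrogen to C1 and give the terminal allene; no stereocenter is touched.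

Step 17
Reactants: 26 allene
Product: 27 primary alcohol (C14–OH; 7,13-bis-O-TBS)
Conditions: HF·pyridine, pyridine, THF, 0 °C
Reagents that add atoms: none
Why: Buffered fluoride cleaves the primary silyl ether much faster than the two secondary ones.

Step 18
Reactants: 27 primary alcohol
Product: 28 allenyl aldehyde (C14 aldehyde with 13S silyloxy group)
Conditions: Dess–Martin periodinane, NaHCO3, CH2Cl2, 0 °C; used at once
Reagents that add atoms: none
Why: Dess–Martin oxidation gives the α-silyloxy aldehyde without epimerising C13 and without touching the allene or epoxide.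

Step 19
Reactants: 28 allenyl aldehyde
Product: 31 (1S,3R,4R,7R,12S,13S,14R)-7,13-bis-O-TBS-3,4-epoxy-14-hydroxycembra-8(19),15(17)-dien-16-oic acid, via nickelalactone 29 (not isolated), via nickel alkoxide carboxylate 30 (not isolated)
Conditions: Ni(cod)2 (1.5 equiv), DBU (3 equiv), CO2 (1 atm), THF, 0 °C; 28 added over 8 h to 2 mM; rt, 12 h; aq. NH4Cl/citric acid (pH 4)
Reagents that add atoms: carbon dioxide, O=C=O
Why: Proposed new method: DBU-ligated Ni(0) couples the terminal C15=C17 π-bond of the allene oxidatively with CO2 to the five-membered oxanickelacycle 29 (C15–C16 bond), an allylnickel carboxylate with nickel on C17 and the chain cis to it; the tethered aldehyde then inserts through a six-membered chair transition state with allyl transposition (C1–C14 bond, exocyclic C15=C17) to give 30, which work-up protonates to 31. The closest known reaction type is the nickel(0)-mediated sequential addition of CO2 and an aldehyde to a terminal allene, known intermolecularly with aromatic aldehydes; its use with a tethered aliphatic aldehyde to close a macrocycle is new. The 14-membered carbocycle closes in a 14-exo-trig mode (allyl γ-carbon C1 onto the C14 carbonyl); the lactone ring is not closed here, but both of its C–C bonds are now in place. C1 and C14 should be set syn (the later cis fusion) by the Z-type allyl geometry in the chair, and the sense at C14 by attack anti to the non-chelating C13 silyloxy group (Felkin–Anh/Cornforth), which is why C13 is carried as the S epimer. The step needs CO2 capture at the allene before nickel engages the aldehyde (CO2 atmosphere, DBU, 0 °C, no allylic ester in the substrate), reaction through C1 and not C17 (the nickel–CH2 σ-allyl reacts at its substituted terminus), and cyclisation over oligomerisation (the allylnickel is stoichiometric and persistent, so slow addition to high dilution should suffice).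

Step 20
Reactants: 31 hydroxy acid
Product: 32 (1S,3R,4R,7R,12S,13S,14R)-7,13-bis-O-TBS-3,4-epoxycembra-8(19),15(17)-dien-16,14-olide
Conditions: EDC·HCl, DMAP, CH2Cl2, 0 °C → rt
Reagents that add atoms: none
Why: Carbodiimide-mediated lactonisation (5-exo-trig acyl substitution) of the cis γ-hydroxy acid under non-acidic conditions, so the epoxide is not opened by the carboxyl group; no stereocenter changes.

Step 21
Reactants: 32 bis-silyl lactone
Product: 33 7,13-diol (13S)
Conditions: HF·pyridine, excess pyridine, THF, 0 °C → rt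
Reagents that add atoms: none
Why: Fluoride-mediated cleavage of both secondary silyl ethers; the pyridine buffer is meant to keep the medium too weakly acidic for the freed C7 hydroxyl to open the epoxide across the ring.

Step 22
Reactants: 33 diol
Product: 34 7-O-acetyl-13-epi alcohol
Conditions: Ac2O, pyridine, CH2Cl2, 0 °C
Reagents that add atoms: acetic anhydride, CC(=O)OC(C)=O
Why: Kinetically selective acylation of the allylic C7 hydroxyl, which is much less hindered than the C13 hydroxyl flanked by two methine carbons; configuration at C7 is retained.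

Step 23
Reactants: 34 7-O-acetyl-13-epi alcohol
Product: 35 (1S,3R,4R,7R,12S,13R,14R)-7,13-diacetoxy-3,4-epoxycembra-8(19),15(17)-dien-16,14-olide (target)
Conditions: PPh3, DIAD, AcOH, toluene, 0 °C → rt
Reagents that add atoms: acetic acid, CC(=O)O
Why: Mitsunobu esterification: acetate displaces the C13 oxyphosphonium with inversion (S → R), and the lactone carbonyl, locked s-trans in the five-membered ring, cannot act as a neighbouring group, so the last acetate and the correct C13 configuration arrive together.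

**Compound list**
1 | prop-2-yn-1-ol | C#CCO | starting material
2 | 1-methoxy-4-[(prop-2-yn-1-yloxy)methyl]benzene | COc1ccc(COCC#C)cc1 | intermediate
3 | geraniol, (2E)-3,7-dimethylocta-2,6-dien-1-ol | CC(C)=CCC/C(C)=C/CO | starting material
4 | (2R,3R)-2,3-epoxygeraniol | OC[C@H]1O[C@]1(C)CCC=C(C)C | intermediate
5 | [(2R,3R)-3-methyl-3-(4-methylpent-3-en-1-yl)oxiran-2-yl]methyl triflate | FC(F)(F)S(=O)(=O)OC[C@H]1O[C@]1(C)CCC=C(C)C | intermediate
6 | lithium 3-[(4-methoxybenzyl)oxy]prop-1-yn-1-ide | [Li]C#CCOCc1ccc(OC)cc1 | intermediate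
7 | 1-methoxy-4-[({4-[(2R,3R)-3-methyl-3-(4-methylpent-3-en-1-yl)oxiran-2-yl]but-2-yn-1-yl}oxy)methyl]benzene | COc1ccc(COCC#CC[C@H]2O[C@]2(C)CCC=C(C)C)cc1 | intermediate
8 | 3-[(2R,3R)-3-{4-[(4-methoxybenzyl)oxy]but-2-yn-1-yl}-2-methyloxiran-2-yl]propanal | COc1ccc(COCC#CC[C@H]2O[C@]2(C)CCC=O)cc1 | intermediate
9 | but-3-en-1-ylmagnesium bromide | C=CCC[Mg]Br | starting material
10 | 2,3-dibromoprop-1-ene | C=C(Br)CBr | starting material
11 | 2-bromohepta-1,6-diene | C=C(Br)CCCC=C | intermediate
12 | methyl acrylate | C=CC(=O)OC | starting material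
13 | methyl (2E)-7-bromoocta-2,7-dienoate | C=C(Br)CCC/C=C/C(=O)OC | intermediate
14 | (2E)-7-bromoocta-2,7-dien-1-ol | C=C(Br)CCC/C=C/CO | intermediate
15 | [(2R,3R)-3-(4-bromopent-4-en-1-yl)oxiran-2-yl]methanol | OC[C@H]1O[C@@H]1CCCC(Br)=C | intermediate
16 | (2S,3S)-7-bromo-3-methyloct-7-ene-1,2-diol | C=C(Br)CCC[C@H](C)[C@H](O)CO | intermediate
17 | (2S,3S)-7-bromo-3-methyloct-7-ene-1,2-diyl bis(TBS) ether | C=C(Br)CCC[C@H](C)[C@H](O[Si](C)(C)C(C)(C)C)CO[Si](C)(C)C(C)(C)C | intermediate
18 | 2-lithio alkene from 17 (vinyllithium) | [Li]C(=C)CCC[C@H](C)[C@H](O[Si](C)(C)C(C)(C)C)CO[Si](C)(C)C(C)(C)C | intermediate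
19 | coupled allylic alcohol, both C7 epimers (17-O-PMB, 13,14-bis-O-TBS) | COc1ccc(COCC#CC[C@H]2O[C@]2(C)CCC(O)C(=C)CCC[C@H](C)[C@H](O[Si](C)(C)C(C)(C)C)CO[Si](C)(C)C(C)(C)C)cc1 | intermediate
20 | C7 enone | COc1ccc(COCC#CC[C@H]2O[C@]2(C)CCC(=O)C(=C)CCC[C@H](C)[C@H](O[Si](C)(C)C(C)(C)C)CO[Si](C)(C)C(C)(C)C)cc1 | intermediate
21 | (7R)-allylic alcohol | COc1ccc(COCC#CC[C@H]2O[C@]2(C)CC[C@@H](O)C(=C)CCC[C@H](C)[C@H](O[Si](C)(C)C(C)(C)C)CO[Si](C)(C)C(C)(C)C)cc1 | intermediate
22 | 7-O-TBS ether (17-O-PMB, 7,13,14-tris-O-TBS) | COc1ccc(COCC#CC[C@H]2O[C@]2(C)CC[C@@H](O[Si](C)(C)C(C)(C)C)C(=C)CCC[C@H](C)[C@H](O[Si](C)(C)C(C)(C)C)CO[Si](C)(C)C(C)(C)C)cc1 | intermediate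
23 | propargylic alcohol (C17–OH) | OCC#CC[C@H]1O[C@]1(C)CC[C@@H](O[Si](C)(C)C(C)(C)C)C(=C)CCC[C@H](C)[C@H](O[Si](C)(C)C(C)(C)C)CO[Si](C)(C)C(C)(C)C | intermediate
24 | N-propargyl-N-(2-nitrophenylsulfonyl)hydrazine adduct | NN(CC#CC[C@H]1O[C@]1(C)CC[C@@H](O[Si](C)(C)C(C)(C)C)C(=C)CCC[C@H](C)[C@H](O[Si](C)(C)C(C)(C)C)CO[Si](C)(C)C(C)(C)C)S(=O)(=O)c1ccccc1[N+](=O)[O-] | intermediate
25 | propargylic diazene | N=NCC#CC[C@H]1O[C@]1(C)CC[C@@H](O[Si](C)(C)C(C)(C)C)C(=C)CCC[C@H](C)[C@H](O[Si](C)(C)C(C)(C)C)CO[Si](C)(C)C(C)(C)C | intermediate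
26 | terminal allene (7,13,14-tris-O-TBS) | C=C=CC[C@H]1O[C@]1(C)CC[C@@H](O[Si](C)(C)C(C)(C)C)C(=C)CCC[C@H](C)[C@H](O[Si](C)(C)C(C)(C)C)CO[Si](C)(C)C(C)(C)C | intermediate
27 | allenyl primary alcohol (C14–OH) | C=C=CC[C@H]1O[C@]1(C)CC[C@@H](O[Si](C)(C)C(C)(C)C)C(=C)CCC[C@H](C)[C@H](O[Si](C)(C)C(C)(C)C)CO | intermediate
28 | allenyl aldehyde (key-step substrate) | C=C=CC[C@H]1O[C@]1(C)CC[C@@H](O[Si](C)(C)C(C)(C)C)C(=C)CCC[C@H](C)[C@H](O[Si](C)(C)C(C)(C)C)C=O | intermediate
29 | oxanickelacycle (nickelalactone, σ-allyl form, DBU ligands omitted) | O=C1O[Ni]C/C1=C\C[C@H]2O[C@]2(C)CC[C@@H](O[Si](C)(C)C(C)(C)C)C(=C)CCC[C@H](C)[C@H](O[Si](C)(C)C(C)(C)C)C=O | intermediate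
30 | macrocyclic nickel(II) alkoxide carboxylate (DBU ligands omitted) | C=C1CCC[C@H](C)[C@H](O[Si](C)(C)C(C)(C)C)[C@@H]2O[Ni]OC(=O)C(=C)[C@@H]2C[C@H]2O[C@]2(C)CC[C@H]1O[Si](C)(C)C(C)(C)C | intermediate
31 | (1S,3R,4R,7R,12S,13S,14R)-7,13-bis-O-TBS-3,4-epoxy-14-hydroxycembra-8(19),15(17)-dien-16-oic acid | C=C1CCC[C@H](C)[C@H](O[Si](C)(C)C(C)(C)C)[C@H](O)[C@H](C(=C)C(=O)O)C[C@H]2O[C@]2(C)CC[C@H]1O[Si](C)(C)C(C)(C)C | intermediate
32 | 7,13-bis-O-TBS 13-epi lactone | C=C1CCC[C@H](C)[C@H](O[Si](C)(C)C(C)(C)C)[C@@H]2OC(=O)C(=C)[C@@H]2C[C@H]2O[C@]2(C)CC[C@H]1O[Si](C)(C)C(C)(C)C | intermediate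
33 | 7,13-diol lactone (13S) | C=C1CCC[C@H](C)[C@H](O)[C@@H]2OC(=O)C(=C)[C@@H]2C[C@H]2O[C@]2(C)CC[C@H]1O | intermediate
34 | 7-O-acetyl 13-epi alcohol | C=C1CCC[C@H](C)[C@H](O)[C@@H]2OC(=O)C(=C)[C@@H]2C[C@H]2O[C@]2(C)CC[C@H]1OC(C)=O | intermediate
35 | CNP0323853.1, (1S,3R,4R,7R,12S,13R,14R)-7,13-diacetoxy-3,4-epoxycembra-8(19),15(17)-dien-16,14-olide | C=C1CCC[C@H](C)[C@@H](OC(C)=O)[C@@H]2OC(=O)C(=C)[C@@H]2C[C@H]2O[C@]2(C)CC[C@H]1OC(C)=O | target

**Totals**
Total step count: 23. Longest linear sequence: 19 steps (steps 5–10, then 11–23).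

**Steps most likely to fail**

Step 19 (Proposed new method). Nickel(0) may consume the aldehyde or oligomerise the chain before CO2 capture. DBU may epimerise C13. The allyl transfer may show poor facial selectivity at C14 or a wrong syn/anti sense at C1. The fallback is the classical intramolecular Barbier route; it sets out from 23 and comes back at 32. Palladium-catalysed syn-hydrostannation of 23 (Bu3SnH, cat. PdCl2(PPh3)2, THF), with the hydroxyl directing tin to the proximal carbon, should give the (2E)-2-stannyl allylic alcohol F1. Iododestannylation (I2, CH2Cl2, 0 °C) would give the vinyl iodide F2. Methoxycarbonylation (CO, MeOH, Et3N, cat. PdCl2(PPh3)2) would give the (2E)-2-(hydroxymethyl)alk-2-enoate F3. Appel bromination (CBr4, PPh3) would give the (2Z)-2-(bromomethyl)alk-2-enoate F4. Selective cleavage of the primary silyl ether (HF·pyridine, pyridine, 0 °C) would give the bromo alcohol F5, and Dess–Martin oxidation the bromo aldehyde F6. Indium-mediated intramolecular Barbier allylation at high dilution (In, THF/H2O) should give the macrocyclic hydroxy ester F7 (Z-type allylmetal → syn; non-chelating α-silyloxy aldehyde → anti to O13). F7 should lactonise, spontaneously or with a trace of acid at 0 °C, to 32.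

Step 23. The hindered C13 hydroxyl may be activated too slowly, or the oxyphosphonium may eliminate instead of being displaced. The fallback replaces substitution by oxidation and reduction; it sets out from 34 and comes back at 35. Dess–Martin oxidation would give the C13 ketone F8. Luche reduction (NaBH4, CeCl3, MeOH, −78 °C), with hydride expected anti to the C14–O bond (polar Felkin–Anh) and no conjugate reduction of the methylene lactone, should give the (13R)-alcohol F9. Acetylation (Ac2O, DMAP, pyridine) would give 35.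

Step 21. Forcing fluoride cleavage of the hindered C13 silyl ether may let the freed C7 hydroxyl open the epoxide across the ring under the acidic medium. The fallback removes the silyl groups one at a time so that no free C7 hydroxyl is present during the slow cleavage; it sets out from 32 and comes back at 34. Brief buffered HF·pyridine at 0 °C should remove only the allylic C7 silyl ether to give the 7-hydroxy 13-silyl ether F10. Acetylation (Ac2O, pyridine) would give the 7-acetate 13-silyl ether F11. Cleavage of the remaining silyl ether (HF·pyridine, rt) would give 34, and step 22 is then not needed.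

**Further compounds**
F1 | step 19 | (2E)-2-(tributylstannyl) allylic alcohol from 23 | OC/C([Sn](CCCC)(CCCC)CCCC)=C\C[C@H]1O[C@]1(C)CC[C@@H](O[Si](C)(C)C(C)(C)C)C(=C)CCC[C@H](C)[C@H](O[Si](C)(C)C(C)(C)C)CO[Si](C)(C)C(C)(C)C
F2 | step 19 | (2E)-2-iodo allylic alcohol | OC/C(I)=C\C[C@H]1O[C@]1(C)CC[C@@H](O[Si](C)(C)C(C)(C)C)C(=C)CCC[C@H](C)[C@H](O[Si](C)(C)C(C)(C)C)CO[Si](C)(C)C(C)(C)C
F3 | step 19 | methyl (2E)-2-(hydroxymethyl)alk-2-enoate | OC/C(C(=O)OC)=C\C[C@H]1O[C@]1(C)CC[C@@H](O[Si](C)(C)C(C)(C)C)C(=C)CCC[C@H](C)[C@H](O[Si](C)(C)C(C)(C)C)CO[Si](C)(C)C(C)(C)C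
F4 | step 19 | methyl (2Z)-2-(bromomethyl)alk-2-enoate | BrC/C(C(=O)OC)=C\C[C@H]1O[C@]1(C)CC[C@@H](O[Si](C)(C)C(C)(C)C)C(=C)CCC[C@H](C)[C@H](O[Si](C)(C)C(C)(C)C)CO[Si](C)(C)C(C)(C)C
F5 | step 19 | bromo ester primary alcohol (C14–OH) | BrC/C(C(=O)OC)=C\C[C@H]1O[C@]1(C)CC[C@@H](O[Si](C)(C)C(C)(C)C)C(=C)CCC[C@H](C)[C@H](O[Si](C)(C)C(C)(C)C)CO
F6 | step 19 | bromo ester aldehyde (C14 aldehyde) | BrC/C(C(=O)OC)=C\C[C@H]1O[C@]1(C)CC[C@@H](O[Si](C)(C)C(C)(C)C)C(=C)CCC[C@H](C)[C@H](O[Si](C)(C)C(C)(C)C)C=O
F7 | step 19 | macrocyclic hydroxy methyl ester | C=C1CCC[C@H](C)[C@H](O[Si](C)(C)C(C)(C)C)[C@H](O)[C@H](C(=C)C(=O)OC)C[C@H]2O[C@]2(C)CC[C@H]1O[Si](C)(C)C(C)(C)C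
F8 | step 23 | C13 ketone of 34 | C=C1CCC[C@H](C)C(=O)[C@@H]2OC(=O)C(=C)[C@@H]2C[C@H]2O[C@]2(C)CC[C@H]1OC(C)=O
F9 | step 23 | (13R)-alcohol, 7-acetate | C=C1CCC[C@H](C)[C@@H](O)[C@@H]2OC(=O)C(=C)[C@@H]2C[C@H]2O[C@]2(C)CC[C@H]1OC(C)=O
F10 | step 21 | 7-hydroxy 13-O-TBS lactone | C=C1CCC[C@H](C)[C@H](O[Si](C)(C)C(C)(C)C)[C@@H]2OC(=O)C(=C)[C@@H]2C[C@H]2O[C@]2(C)CC[C@H]1O
F11 | step 21 | 7-O-acetyl 13-O-TBS lactone | C=C1CCC[C@H](C)[C@H](O[Si](C)(C)C(C)(C)C)[C@@H]2OC(=O)C(=C)[C@@H]2C[C@H]2O[C@]2(C)CC[C@H]1OC(C)=O
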